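**Target:** 5,7-dihydroxy-2-(5-hydroxy-2,4-dimethoxyphenyl)-3,6,8-trimethoxy-4H-chromen-4-one (23), COc1cc(OC)c(-c2oc3c(OC)c(O)c(OC)c(O)c3c(=O)c2OC)cc1O

## Structural features

The target is a flavone: a 4H-chromen-4-one in which the benzo ring A (C4a, C5–C8, C8a) is fused to the 4-pyranone ring C (O1, C2, C3, C4), and C2 carries the aryl ring B through the C2–C1' bond. Ring A has no hydrogen: it carries OH on C5, OMe on C6, OH on C7 and OMe on C8. Ring C carries OMe on C3, and ring B is a 5-hydroxy-2,4-dimethoxyphenyl group. There is no stereocentre, so every selectivity question is regiochemical: of eight peripheral oxygens, exactly three (O5, O7, O5') must finish as free phenols and five as methyl ethers. The fragile points are the free phenols on very electron-rich rings (O5 stands para to the C8 methoxyl, a quinone-forming arrangement), the pyranone, which opens at C2 under hot hydroxide, and the methyl ether on C3 next to the C4 carbonyl, which strong Lewis acids cleave. The final unmasking therefore has to be neutral. The real difficulty is the hexasubstituted ring A, the differentiation of its oxygens from each other and from those of ring B, and the oxygen on C3, which sits on the α-carbon of an electron-poor enone. The key step exploits two facts. C4 is a lone carbonyl carbon between C4a of ring A and C3, so it can enter as carbon monoxide between an aryl iodide carbon and an alkyne terminus. And with O1 and O5 both written as free hydroxyls, ring A is mirror-symmetric about the C4a···C7 axis, so a 2-iodoresorcinol needs no differentiation of its two hydroxyls.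

## Logic of the disconnections

**23 back to 22.** The three O–CH2Ph bonds on O5, O7 and O5' are cut. The three phenols are the oxidation-prone part of the target and would compete in every methylation, so they are carried as one kind of ether and freed together. The gain is that every earlier compound is non-phenolic at these positions. The demand is a neutral hydrogenolysis that leaves C2=C3 and five methyl ethers alone.

**22 back to 21.** The O–CH3 bond on O3 is cut. With every other oxygen capped, methylation has a single site and needs no selectivity. The demand is only an ordinary O-alkylation of an acidic enolic hydroxyl.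

**21 back to 19 (through 20).** The C3–O bond is cut. The alkyne-derived C3 necessarily arrives as C–H, and C2=C3 is the only non-aromatic double bond, so epoxidation and acid isomerisation of the oxirane place the oxygen exactly there. The demand is an electrophilic oxidant that finds no free phenol in the molecule, which leads to the next cut.

**19 back to 18.** The O–CH2Ph bond on O5 is cut. The annulation has to deliver O5 as a free hydroxyl, because it is the second hydroxyl of the symmetric precursor. Leaving it free during the C3 oxidation would expose a para-methoxyphenol on a penta-oxygenated ring to the dioxirane, so it is capped first; this is the one change of design, and it costs one step. The cap is benzyl, so no extra deprotection step arises. The demand is alkylation of a chelated, flanked phenol.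

**18 back to 7, 15 and 14.** C4a–C4, C4–C3 and O1–C2 are cut and ring C disappears. The cut separates the two aromatic rings completely and reduces C4 to a one-carbon gas. Because 7 is symmetric and its iodine sits on the only free carbon, no regiochemical question remains. The demand is that carbonylation precedes alkynylation and that closure is six-membered.

**7 back to 6.** The C–I bond is cut. The carbon between the two hydroxyls is the only unsubstituted ring carbon of 6 and is doubly ortho-activated. The demand is an iodination mild enough not to oxidise the ring.

**6 back to 4 (through 5).** The two aryl C–OH bonds are cut to C–Br bonds. Two hydroxyls that are meta to each other cannot be placed by direct oxidation, but two bromines can be placed there by electrophilic substitution. The demand is a C–O coupling that runs twice on an electron-rich ring.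

**4 back to 2 (through 3) and 2 back to 1.** The two C–Br bonds and then the O–CH2Ph bond are cut. Benzylation of 1 is what steers the halogen: in 1 the free hydroxyl would direct para, while in 2 the central alkoxy group is twisted out of conjugation and the two methoxyls direct to the two positions wanted. The gain is a cheap, symmetric starting material. The demand is clean double substitution without attack para to the benzyloxy group.

**14 back to 13.** The bond between the ring-bound alkyne carbon and the terminal carbon is cut (one-carbon homologation of an aldehyde). The demand is a base-mild homologation of an electron-rich, weakly electrophilic aldehyde.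

**13 back to 11 (through 12), 11 back to 10, 10 back to 8 (through 9).** The aryl–CHO bond, the O–CH2Ph bond and the aryl C–O bond are cut in turn. The formyl group of 8 is used once as a handle to introduce the oxygen by aryl migration, and is then reinstalled one position away. There the two methoxyls (ortho and para) jointly direct it, which is exactly the substitution pattern of ring B.

## Other disconnections considered

**Alternative 1:** Cut O1–C8a and C4–C4a, the two bonds that tie ring A to the heterocycle. This leads to 3,5-bis(benzyloxy)-4-methoxybenzyne A3, generated with CsF from the silylaryl triflate A2, and to the 2,3-dimethoxyacrylic acid A4.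

- Forward key step: the carboxylate oxygen of A4 adds to the aryne carbon remote from the flanking benzyloxy group. The aryl anion then attacks the acyl carbon and the four-membered intermediate opens to the ortho-hydroxyaryl ketone A1. The phenol of A1 would next add to the β-carbon and expel the β-methoxy group to give chromenone A5.
- In favour: the C3 methoxyl arrives inside A4, so neither a C3 oxidation nor a protection of O5 after ring closure is needed. On this point the alternative is better than the chosen plan. It also uses no transition metal and no toxic gas.
- Against: A1 carries hydrogen on the carbon that becomes C8. This is not an accident of drawing: the regiochemistry of the aryne addition rests on a single alkoxy group next to the triple bond, and an aryne that already carried the C8 methoxyl would have alkoxy groups on both sides and lose that bias. The C8 methoxyl would therefore have to be put on A5 by halogenation and C–O coupling. In addition, A2 is a penta-substituted arene and A4 a tetrasubstituted enol-ether acid of defined geometry, each a multistep target in itself. Simple O-arylation (protonation of the aryl anion before acyl transfer) competes with insertion.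
- Comparison: on structure, the chosen plan has all four ring A oxygens in place before annulation and needs no bias because of symmetry, whereas the alternative must leave C8 bare. On mechanism, an anionic cascade sensitive to proton sources stands against an organometallic cascade sensitive to the order of CO and alkyne uptake; the risks are comparable. On step economy, the alternative is better after ring closure as far as C3 is concerned, but worse overall because of C8 and the length of the route to A2.

**Alternative 2:** Cut C3–C4 and C2=C3, so that C3 is excised as a one-carbon unit, (methoxymethylidene)triphenylphosphorane A8. What remains is the acid chloride A7, in which O1 is already acylated by the ring B acid.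

- Forward key step: A8 is C-acylated by the acid chloride function of A7 (C3–C4), a second equivalent serving as base. The phosphorus-stabilised carbon then olefinates the neighbouring aryl ester carbonyl in an intramolecular Wittig reaction (C2=C3) to give A6, which is the same compound as 22.
- In favour: the alternative lands directly on 22, so steps 10 to 12 of the chosen route would not be needed. This is a clear advantage after the key step. It also avoids palladium and gas, and O3 is never made by oxidation.
- Against: A7 requires a fully substituted salicylic acid whose two ortho oxygens are different (one benzyl ether, one aroyl ester). The mirror symmetry that the chosen plan uses is therefore destroyed early, and a desymmetrising monoprotection, a carboxylation at the hindered carbon, an O-aroylation and an acid chloride formation beside an aryl ester are all needed. A8 is a non-stabilised, strongly basic ylide that can also attack the aryl ester. The ring-closing olefination of an ester by an acyl-stabilised ylide is slow, and here it is hindered on both sides.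
- Comparison: on structure, both plans fix every ring A oxygen before ring C closes, and the alternative fixes O3 as well. On mechanism, the chosen cascade has direct precedent on 2-iodophenols, while the ylide cascade puts all its risk into one hindered olefination. On step economy, the alternative is better after the key step (one step against four) and worse before it, so the totals are about equal.

**Alternative 3:** Cut C4a–C5 inside ring A, so that ring A comes from the open-chain tetraketo ester A10.

- Forward key step: base forms the enolate at the C4a methylene, the only CH2 and the only doubly activated position without a methoxyl. Claisen attack on the ester carbon closes the six-membered carbocycle, and enolisation aromatises it to the acylphloroglucinol A9. Cyclodehydration through either ortho hydroxyl would give the 5'-O-benzyl flavone A11, one hydrogenolysis away from 23.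
- In favour: every oxygen, O3 included, is in place before the ring forms, and O5 and O7 never need protection. The phloroglucinol core is symmetric, which is the equal of the symmetry argument of the chosen plan. The two steps after the key step are fewer than the four of the chosen plan, and on that count the alternative is better.
- Against: A10 has nine contiguous reactive carbons. Aldol closures onto ketone carbonyls, O-attack on the ester to give hydroxypyranones, and retro-Claisen cleavage by the base all compete with the wanted C-acylation. No dependable way exists to assemble a chain with three α-methoxy ketone units.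
- Comparison: on structure, the alternative builds ring A and the chosen plan buys it (from 1). On mechanism, the alternative relies on aromatisation as the only driving force to sort many enolate pathways, while the chosen plan relies on a catalytic cycle with a defined order of events. On step economy, the alternative is the shortest on paper after the key step, but reaching A10 is likely to take more steps than the eight that lead to 7 and 14, and with far less certainty.

Key step: step 9

**Remarks on the chemistry.** Epoxide 20 is formed as a racemate and is drawn as one enantiomer; its two stereocentres are lost within the same step. The annulation components 7, 15 and 14 and the annulation product 18 map atom for atom onto the target and are used unchanged.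

## Route

Step 1
Reactants: 1 2,6-dimethoxyphenol (syringol)
Product: 2 2-(benzyloxy)-1,3-dimethoxybenzene
Conditions: BnBr, K2CO3, DMF, 60 °C
Reagents that add atoms: benzyl bromide, BrCc1ccccc1
Why: Williamson ether synthesis on the phenoxide; capping the oxygen also switches off its para-directing effect, which the next step relies on.

Step 2
Reactants: 2 2-(benzyloxy)-1,3-dimethoxybenzene
Product: 4 3-(benzyloxy)-1,5-dibromo-2,4-dimethoxybenzene, via monobromide 3 (not isolated)
Conditions: NBS (2.1 equiv), MeCN, 0 °C to rt, dark
Reagents that add atoms: N-bromosuccinimide, O=C1CCC(=O)N1Br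
Why: Electrophilic aromatic bromination; the central benzyloxy group is twisted out of conjugation by its two neighbours, so each methoxyl directs to its own ortho carbon, which is also para to the other methoxyl, and the second bromine should enter 3 at the mirror-image position while the carbon para to the benzyloxy group stays free.

Step 3
Reactants: 4 3-(benzyloxy)-1,5-dibromo-2,4-dimethoxybenzene
Product: 6 5-(benzyloxy)-4,6-dimethoxybenzene-1,3-diol, via bromophenol 5 (not isolated)
Conditions: Pd2(dba)3 (2 mol%), t-BuXPhos (8 mol%), KOH, 1,4-dioxane/H2O, 100 °C, argon; then aq. HCl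
Reagents that add atoms: potassium hydroxide, [K+].[OH-]
Why: Palladium-catalysed C–O coupling of aryl bromides with hydroxide (Buchwald–Hartwig-type hydroxylation); the bulky biaryl phosphine drives the C–O reductive elimination, the coupling runs twice through 5, and benzyl and methyl ethers are inert to aqueous KOH.

Step 4
Reactants: 6 5-(benzyloxy)-4,6-dimethoxybenzene-1,3-diol
Product: 7 5-(benzyloxy)-2-iodo-4,6-dimethoxybenzene-1,3-diol
Conditions: I2 (1.05 equiv), NaHCO3, THF/H2O, 0 °C
Reagents that add atoms: iodine, II
Why: Electrophilic iodination of a resorcinol at the carbon between the two hydroxyls, which is the only unsubstituted ring carbon; the bicarbonate buffer and low temperature should keep the mild oxidant from attacking the electron-rich ring.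

Step 5
Reactants: 8 2,4-dimethoxybenzaldehyde
Product: 10 2,4-dimethoxyphenol, via aryl formate 9 (not isolated)
Conditions: mCPBA, CH2Cl2, 0 °C to rt; then K2CO3 (cat.), MeOH, rt
Reagents that add atoms: 3-chloroperoxybenzoic acid (mCPBA), OOC(=O)c1cccc(Cl)c1
Why: Dakin-type oxidation; Baeyer–Villiger migration of the electron-rich aryl group in the peracid adduct gives formate 9, which methanol transesterifies to the phenol.

Step 6
Reactants: 10 2,4-dimethoxyphenol
Product: 11 1-(benzyloxy)-2,4-dimethoxybenzene
Conditions: BnBr, K2CO3, acetone, reflux
Reagents that add atoms: benzyl bromide, BrCc1ccccc1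
Why: Williamson ether synthesis; the benzyl group masks the future O5' hydroxyl until the last step.

Step 7
Reactants: 11 1-(benzyloxy)-2,4-dimethoxybenzene
Product: 13 5-(benzyloxy)-2,4-dimethoxybenzaldehyde, via iminium chloride 12 (not isolated)
Conditions: POCl3, DMF, 0 to 60 °C; then aq. NaOH, rt
Reagents that add atoms: N,N-dimethylformamide, CN(C)C=O; water, O
Why: Vilsmeier–Haack formylation; the chloroiminium ion should attack the carbon that is ortho to one methoxyl and para to the other (the carbon between the two methoxyls is shielded and the one next to the benzyloxy group is meta to both), and 12 is hydrolysed on work-up.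

Step 8
Reactants: 13 5-(benzyloxy)-2,4-dimethoxybenzaldehyde
Product: 14 1-(benzyloxy)-5-ethynyl-2,4-dimethoxybenzene
Conditions: dimethyl (1-diazo-2-oxopropyl)phosphonate, K2CO3, MeOH/THF, 0 °C to rt
Reagents that add atoms: dimethyl (1-diazo-2-oxopropyl)phosphonate, COP(=O)(OC)C(=[N+]=[N-])C(C)=O
Why: Seyferth–Gilbert homologation in the Ohira–Bestmann variant; methoxide deacylates the reagent, olefination of the aldehyde gives a diazoalkene, and loss of nitrogen with a 1,2-hydrogen shift in the alkylidene carbene gives the terminal alkyne under conditions that touch no ether.

Step 9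
Reactants: 7 5-(benzyloxy)-2-iodo-4,6-dimethoxybenzene-1,3-diol; 15 carbon monoxide; 14 1-(benzyloxy)-5-ethynyl-2,4-dimethoxybenzene
Product: 18 7-(benzyloxy)-2-[5-(benzyloxy)-2,4-dimethoxyphenyl]-5-hydroxy-6,8-dimethoxy-4H-chromen-4-one, via ynone 16 (not isolated), via enaminone 17 (not isolated)
Conditions: PdCl2(PPh3)2 (5 mol%), Et2NH, 15 (10 bar), 100 °C, autoclave
Reagents that add atoms: none
Why: PdCl2(PPh3)2 is reduced in the flask to zerovalent palladium, which inserts into the C–I bond of 7; migratory insertion of 15 gives an aroylpalladium iodide, and amine-assisted transfer of the alkynyl group of 14 followed by reductive elimination forms C4a–C4 and C4–C3 in ynone 16. Diethylamine adds to the β-carbon of 16 to give enaminone 17, and one of the two equivalent phenols then attacks the same carbon and expels the amine, forming O1–C2. Ring C thus closes by a 6-endo addition–elimination at a trigonal carbon (formally 6-endo-dig with respect to 16). The closest known reaction type is the palladium-catalysed carbonylative coupling of 2-iodophenols with terminal alkynes to flavones (carbonylative Sonogashira coupling with cyclisation). No stereocentre is formed. Three selectivities are needed: carbonylation before alkynylation, which the CO pressure, the absence of copper and the fast CO insertion at an electron-rich, doubly ortho-substituted arylpalladium species should secure; six-membered instead of five-membered (aurone) closure, which the enaminone pathway secures because the amine-bearing β-carbon is the only electrophilic site left; and the choice of hydroxyl, which needs no control because 7 is mirror-symmetric and its iodine occupies the only free carbon. The second hydroxyl ends as the chelated O5–H of 18.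

Step 10
Reactants: 18 7-(benzyloxy)-2-[5-(benzyloxy)-2,4-dimethoxyphenyl]-5-hydroxy-6,8-dimethoxy-4H-chromen-4-one
Product: 19 5,7-bis(benzyloxy)-2-[5-(benzyloxy)-2,4-dimethoxyphenyl]-6,8-dimethoxy-4H-chromen-4-one
Conditions: BnBr, K2CO3, n-Bu4NI (cat.), DMF, 60 °C
Reagents that add atoms: benzyl bromide, BrCc1ccccc1
Why: Williamson ether synthesis on the only free hydroxyl; the polar solvent, heat and in situ benzyl iodide should overcome the hydrogen bond to the C4 carbonyl, and capping O5 removes the last phenol before the oxidation.

Step 11
Reactants: 19 5,7-bis(benzyloxy)-2-[5-(benzyloxy)-2,4-dimethoxyphenyl]-6,8-dimethoxy-4H-chromen-4-one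
Product: 21 5,7-bis(benzyloxy)-2-[5-(benzyloxy)-2,4-dimethoxyphenyl]-3-hydroxy-6,8-dimethoxy-4H-chromen-4-one, via epoxide 20 (not isolated)
Conditions: DMDO (acetone solution, about 3 equiv), CH2Cl2, 0 °C to rt; then p-TsOH·H2O (cat.), CH2Cl2, rt
Reagents that add atoms: dimethyldioxirane, CC1(C)OO1
Why: Dioxirane epoxidation of the C2=C3 bond gives the racemic cis-fused epoxide 20, whose two stereocentres are tied together by the three-membered ring and disappear at once; acid opens the oxirane at C2 to the cation stabilised by O1 and ring B, and loss of H3 gives the flavonol. With every phenol capped, no phenol-to-quinone oxidation can compete.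

Step 12
Reactants: 21 5,7-bis(benzyloxy)-2-[5-(benzyloxy)-2,4-dimethoxyphenyl]-3-hydroxy-6,8-dimethoxy-4H-chromen-4-one
Product: 22 5,7-bis(benzyloxy)-2-[5-(benzyloxy)-2,4-dimethoxyphenyl]-3,6,8-trimethoxy-4H-chromen-4-one
Conditions: MeI, K2CO3, acetone, reflux
Reagents that add atoms: iodomethane, CI
Why: O-Methylation (Williamson) of the acidic enolic 3-hydroxyl, the only hydroxyl in the molecule, so no site selectivity is required.

Step 13
Reactants: 22 5,7-bis(benzyloxy)-2-[5-(benzyloxy)-2,4-dimethoxyphenyl]-3,6,8-trimethoxy-4H-chromen-4-one
Product: 23 5,7-dihydroxy-2-(5-hydroxy-2,4-dimethoxyphenyl)-3,6,8-trimethoxy-4H-chromen-4-one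
Conditions: H2 (1 atm), 10% Pd/C, EtOAc/MeOH, rt
Reagents that add atoms: none
Why: Catalytic hydrogenolysis of three aryl benzyl ethers under neutral conditions; the tetrasubstituted, cross-conjugated C2=C3 bond and the methyl ethers should not react at balloon pressure.

## Compound list

1 | 2,6-dimethoxyphenol (syringol) | COc1cccc(OC)c1O | starting material
2 | 2-(benzyloxy)-1,3-dimethoxybenzene | COc1cccc(OC)c1OCc1ccccc1 | intermediate
3 | 2-(benzyloxy)-4-bromo-1,3-dimethoxybenzene | COc1ccc(Br)c(OC)c1OCc1ccccc1 | intermediate
4 | 3-(benzyloxy)-1,5-dibromo-2,4-dimethoxybenzene | COc1c(Br)cc(Br)c(OC)c1OCc1ccccc1 | intermediate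
5 | 3-(benzyloxy)-5-bromo-2,4-dimethoxyphenol | COc1c(O)cc(Br)c(OC)c1OCc1ccccc1 | intermediate
6 | 5-(benzyloxy)-4,6-dimethoxybenzene-1,3-diol | COc1c(O)cc(O)c(OC)c1OCc1ccccc1 | intermediate
7 | 5-(benzyloxy)-2-iodo-4,6-dimethoxybenzene-1,3-diol | COc1c(O)c(I)c(O)c(OC)c1OCc1ccccc1 | intermediate
8 | 2,4-dimethoxybenzaldehyde | COc1ccc(C=O)c(OC)c1 | starting material
9 | 2,4-dimethoxyphenyl formate | COc1ccc(OC=O)c(OC)c1 | intermediate
10 | 2,4-dimethoxyphenol | COc1ccc(O)c(OC)c1 | intermediate
11 | 1-(benzyloxy)-2,4-dimethoxybenzene | COc1ccc(OCc2ccccc2)c(OC)c1 | intermediate
12 | N-{[5-(benzyloxy)-2,4-dimethoxyphenyl]methylidene}-N-methylmethanaminium chloride | C[N+](C)=Cc1cc(OCc2ccccc2)c(OC)cc1OC.[Cl-] | intermediate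
13 | 5-(benzyloxy)-2,4-dimethoxybenzaldehyde | COc1cc(OC)c(C=O)cc1OCc1ccccc1 | intermediate
14 | 1-(benzyloxy)-5-ethynyl-2,4-dimethoxybenzene | C#Cc1cc(OCc2ccccc2)c(OC)cc1OC | intermediate
15 | carbon monoxide | [C-]#[O+] | starting material
16 | 1-[4-(benzyloxy)-2,6-dihydroxy-3,5-dimethoxyphenyl]-3-[5-(benzyloxy)-2,4-dimethoxyphenyl]prop-2-yn-1-one | COc1cc(OC)c(C#CC(=O)c2c(O)c(OC)c(OCc3ccccc3)c(OC)c2O)cc1OCc1ccccc1 | intermediate
17 | (E)-1-[4-(benzyloxy)-2,6-dihydroxy-3,5-dimethoxyphenyl]-3-[5-(benzyloxy)-2,4-dimethoxyphenyl]-3-(diethylamino)prop-2-en-1-one | CCN(CC)/C(=C/C(=O)c1c(O)c(OC)c(OCc2ccccc2)c(OC)c1O)c1cc(OCc2ccccc2)c(OC)cc1OC | intermediate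
18 | 7-(benzyloxy)-2-[5-(benzyloxy)-2,4-dimethoxyphenyl]-5-hydroxy-6,8-dimethoxy-4H-chromen-4-one | COc1cc(OC)c(-c2cc(=O)c3c(O)c(OC)c(OCc4ccccc4)c(OC)c3o2)cc1OCc1ccccc1 | intermediate
19 | 5,7-bis(benzyloxy)-2-[5-(benzyloxy)-2,4-dimethoxyphenyl]-6,8-dimethoxy-4H-chromen-4-one | COc1cc(OC)c(-c2cc(=O)c3c(OCc4ccccc4)c(OC)c(OCc4ccccc4)c(OC)c3o2)cc1OCc1ccccc1 | intermediate
20 | 4,6-bis(benzyloxy)-1a-[5-(benzyloxy)-2,4-dimethoxyphenyl]-3,5-dimethoxy-1a,7a-dihydro-7H-oxireno[2,3-b]chromen-7-one (racemic, cis-fused: oxirane oxygen on one face, aryl on C1a and H on C7a on the other; one enantiomer drawn) | O=C1c2c(OCc3ccccc3)c(OC)c(OCc3ccccc3)c(OC)c2O[C@]2(c3cc(OCc4ccccc4)c(OC)cc3OC)O[C@H]12 | intermediate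
21 | 5,7-bis(benzyloxy)-2-[5-(benzyloxy)-2,4-dimethoxyphenyl]-3-hydroxy-6,8-dimethoxy-4H-chromen-4-one | COc1cc(OC)c(-c2oc3c(OC)c(OCc4ccccc4)c(OC)c(OCc4ccccc4)c3c(=O)c2O)cc1OCc1ccccc1 | intermediate
22 | 5,7-bis(benzyloxy)-2-[5-(benzyloxy)-2,4-dimethoxyphenyl]-3,6,8-trimethoxy-4H-chromen-4-one | COc1cc(OC)c(-c2oc3c(OC)c(OCc4ccccc4)c(OC)c(OCc4ccccc4)c3c(=O)c2OC)cc1OCc1ccccc1 | intermediate
23 | 5,7-dihydroxy-2-(5-hydroxy-2,4-dimethoxyphenyl)-3,6,8-trimethoxy-4H-chromen-4-one | COc1cc(OC)c(-c2oc3c(OC)c(O)c(OC)c(O)c3c(=O)c2OC)cc1O | target

## Step count and risk

Total step count: 13 steps. Longest linear sequence: 9 steps (steps 1 to 4 and 9 to 13); the ring B branch (steps 5 to 8) has four steps. If 10 is bought instead of made, the total falls by one and the longest linear sequence is unchanged.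

**Step 9 (key step).** Direct alkynylation of the arylpalladium species before CO insertion, followed by 5-endo closure of the resulting alkynylphenol, would divert material to a benzofuran. Capture of the hindered aroylpalladium species by diethylamine or by a phenoxide, and reductive loss of iodine, are further drains. All of these arise because the iodide is flanked by two hydroxyls on a very electron-rich ring. The fallback gives up the carbonylation and builds the same ring by condensation. It sets out from 6 and 13, so steps 4 and 8 are not needed. C-Acetylation of 6 at its only free carbon with Ac2O and BF3·OEt2 at room temperature should give 1-[4-(benzyloxy)-2,6-dihydroxy-3,5-dimethoxyphenyl]ethan-1-one F1. Claisen–Schmidt condensation of F1 with 13 (KOH, EtOH) should give the chalcone (E)-1-[4-(benzyloxy)-2,6-dihydroxy-3,5-dimethoxyphenyl]-3-[5-(benzyloxy)-2,4-dimethoxyphenyl]prop-2-en-1-one F2. Oxidative cyclisation of F2 with catalytic I2 in DMSO at 110 to 120 °C closes ring C through either hydroxyl and comes back to the route at 18.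

**Step 3.** The second C–O coupling may stall on the electron-rich bromophenoxide formed from 5, hydrodebromination may compete, and the dianion of the product may be oxidised by traces of air in hot base. The fallback separates C–B formation from oxidation. It sets out from 4. Miyaura borylation (bis(pinacolato)diboron, PdCl2(dppf), KOAc, 1,4-dioxane, 90 °C) should give 2,2'-[5-(benzyloxy)-4,6-dimethoxy-1,3-phenylene]bis(4,4,5,5-tetramethyl-1,3,2-dioxaborolane) F3. Oxidation of both C–B bonds with H2O2 and NaOH in THF/H2O at 0 °C comes back to the route at 6.

**Step 11.** Epoxidation of the electron-poor C2=C3 bond, shielded by a ring B that the 2'-methoxyl twists out of plane, may be slow enough for oxidation of benzylic C–H bonds or of the alkoxyarenes to compete. The fallback replaces the electrophilic oxidant by deprotonation. It sets out from 19. LDA in THF at –78 °C should remove H3, the most acidic C–H of a flavone, and trapping with B(OMe)3 should give dimethyl {5,7-bis(benzyloxy)-2-[5-(benzyloxy)-2,4-dimethoxyphenyl]-6,8-dimethoxy-4-oxo-4H-chromen-3-yl}boronate F4. Oxidation of F4 in the same flask with H2O2 and AcOH comes back to the route at 21.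

**Step 10.** Alkylation of the chelated, doubly flanked O5–H may stay incomplete, and forcing it with stronger base or heat invites opening of the pyranone at C2. The fallback moves the benzylation to a stage where the hydroxyl is not chelated. It sets out from 7. Monobenzylation with one equivalent of BnBr and K2CO3 in acetone at room temperature should give 3,5-bis(benzyloxy)-2-iodo-4,6-dimethoxyphenol F5, separated from recovered 7 and from the bis-ether. Carbonylative annulation of F5 with 15 and 14 under the conditions of step 9 closes ring C through the one remaining hydroxyl and comes back to the route at 19.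

## Further compounds

F1 | step 9 | 1-[4-(benzyloxy)-2,6-dihydroxy-3,5-dimethoxyphenyl]ethan-1-one | CC(=O)c1c(O)c(OC)c(OCc2ccccc2)c(OC)c1O
F2 | step 9 | (E)-1-[4-(benzyloxy)-2,6-dihydroxy-3,5-dimethoxyphenyl]-3-[5-(benzyloxy)-2,4-dimethoxyphenyl]prop-2-en-1-one | COc1cc(OC)c(/C=C/C(=O)c2c(O)c(OC)c(OCc3ccccc3)c(OC)c2O)cc1OCc1ccccc1
F3 | step 3 | 2,2'-[5-(benzyloxy)-4,6-dimethoxy-1,3-phenylene]bis(4,4,5,5-tetramethyl-1,3,2-dioxaborolane) | COc1c(B2OC(C)(C)C(C)(C)O2)cc(B2OC(C)(C)C(C)(C)O2)c(OC)c1OCc1ccccc1
F4 | step 11 | dimethyl {5,7-bis(benzyloxy)-2-[5-(benzyloxy)-2,4-dimethoxyphenyl]-6,8-dimethoxy-4-oxo-4H-chromen-3-yl}boronate | COB(OC)c1c(-c2cc(OCc3ccccc3)c(OC)cc2OC)oc2c(OC)c(OCc3ccccc3)c(OC)c(OCc3ccccc3)c2c1=O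
F5 | step 10 | 3,5-bis(benzyloxy)-2-iodo-4,6-dimethoxyphenol | COc1c(O)c(I)c(OCc2ccccc2)c(OC)c1OCc1ccccc1
A1 | alternative 1 | (E)-1-[4,6-bis(benzyloxy)-2-hydroxy-5-methoxyphenyl]-3-[5-(benzyloxy)-2,4-dimethoxyphenyl]-2,3-dimethoxyprop-2-en-1-one | CO/C(=C(/OC)C(=O)c1c(O)cc(OCc2ccccc2)c(OC)c1OCc1ccccc1)c1cc(OCc2ccccc2)c(OC)cc1OC
A2 | alternative 1 | 3,5-bis(benzyloxy)-4-methoxy-2-(trimethylsilyl)phenyl trifluoromethanesulfonate | COc1c(OCc2ccccc2)cc(OS(=O)(=O)C(F)(F)F)c([Si](C)(C)C)c1OCc1ccccc1
A3 | alternative 1 | 3,5-bis(benzyloxy)-4-methoxybenzyne (1,2-didehydro form) | COC1=C(OCc2ccccc2)C#CC=C1OCc1ccccc1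
A4 | alternative 1 | (E)-3-[5-(benzyloxy)-2,4-dimethoxyphenyl]-2,3-dimethoxyprop-2-enoic acid | CO/C(=C(/OC)C(=O)O)c1cc(OCc2ccccc2)c(OC)cc1OC
A5 | alternative 1 | 5,7-bis(benzyloxy)-2-[5-(benzyloxy)-2,4-dimethoxyphenyl]-3,6-dimethoxy-4H-chromen-4-one | COc1cc(OC)c(-c2oc3cc(OCc4ccccc4)c(OC)c(OCc4ccccc4)c3c(=O)c2OC)cc1OCc1ccccc1
A6 | alternative 2 | 5,7-bis(benzyloxy)-2-[5-(benzyloxy)-2,4-dimethoxyphenyl]-3,6,8-trimethoxy-4H-chromen-4-one (identical with 22) | COc1cc(OC)c(-c2oc3c(OC)c(OCc4ccccc4)c(OC)c(OCc4ccccc4)c3c(=O)c2OC)cc1OCc1ccccc1
A7 | alternative 2 | 3,5-bis(benzyloxy)-2-(chlorocarbonyl)-4,6-dimethoxyphenyl 5-(benzyloxy)-2,4-dimethoxybenzoate | COc1cc(OC)c(C(=O)Oc2c(OC)c(OCc3ccccc3)c(OC)c(OCc3ccccc3)c2C(Cl)=O)cc1OCc1ccccc1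
A8 | alternative 2 | (methoxymethylidene)triphenylphosphorane | COC=P(c1ccccc1)(c1ccccc1)c1ccccc1
A9 | alternative 3 | 1-[5-(benzyloxy)-2,4-dimethoxyphenyl]-2-methoxy-3-(2,4,6-trihydroxy-3,5-dimethoxyphenyl)propane-1,3-dione (enolisable stereocentre, unassigned) | COc1c(O)c(OC)c(O)c(C(=O)C(OC)C(=O)c2cc(OCc3ccccc3)c(OC)cc2OC)c1O
A10 | alternative 3 | methyl 9-[5-(benzyloxy)-2,4-dimethoxyphenyl]-2,4,8-trimethoxy-3,5,7,9-tetraoxononanoate (three enolisable stereocentres, unassigned mixture) | COC(=O)C(OC)C(=O)C(OC)C(=O)CC(=O)C(OC)C(=O)c1cc(OCc2ccccc2)c(OC)cc1OC
A11 | alternative 3 | 2-[5-(benzyloxy)-2,4-dimethoxyphenyl]-5,7-dihydroxy-3,6,8-trimethoxy-4H-chromen-4-one | COc1cc(OC)c(-c2oc3c(OC)c(O)c(OC)c(O)c3c(=O)c2OC)cc1OCc1ccccc1
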